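**Plan**

Labdane numbering is used throughout. The SMILES is read as methyl (13E)-ent-6α,8α-dihydroxylabd-13-en-15-oate, (5R,6R,8S,9S,10R): a trans-decalin with both hydroxyls equatorial and trans to the C10 methyl (C20).
Retrosynthetic cuts, in order: C13=C14 (olefination of a C13 methyl ketone); the C8–O and C6–O bonds (back to a 7-en-6-one); C9–C11 (organometallic addition to a C9 ketone); C3–C4 (radical closure of ring A); C10–C1 and C10–C20 (enolate chemistry).
The enabling feature is ring B: the C8 methyl (C17) sits para to C5, and C5 carries C4 with its two methyls (C18, C19), which is an isopropenyl group plus one hydrogen atom. Ring B with C17, C4, C18, C19 and the C5 stereocentre is therefore (S)-carvone, and a tertiary radical at C4 can close ring A onto a three-carbon enone (C1–C3) attached to C10.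
Forward: C20 and the acryloyl arm go onto C10 of carvone; ring A closes (C3–C4); the C1 oxygen is removed; the chain is joined at C9; the enone is moved to C6/C7; the two hydroxyls and then the enoate are installed.
Stereochemistry: C5 from carvone; C10 by aldol anti to isopropenyl; C9 by axial protonation anti to C20 (Li/NH3); C8 by enone epoxidation anti to C20; C6 by thermodynamic (equatorial) dissolving-metal reduction; 13E by Horner–Wadsworth–Emmons olefination.

Key step: step 4

**Route**

Step 1
Reactants: 1 (S)-carvone; 2 iodomethane
Product: 4 (5S)-6-methylcarvone (both C6 epimers), via carvone lithium dienolate 3 (not isolated)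
Conditions: LiN(iPr)2, THF, −78 °C; MeI, −78 → −20 °C
Reagents that add atoms: iodomethane, CI
Why: Kinetic α′-deprotonation of the enone followed by SN2 methylation of the cross-conjugated lithium dienolate (enolate alkylation) should give the C6-methyl ketone, and the configuration of the new centre is of no consequence because this carbon is enolised again in step 2.

Step 2
Reactants: 4 (5S)-6-methylcarvone; 5 acrolein
Product: 7 (5R,6S)-6-(1-hydroxyprop-2-en-1-yl)-6-methylcarvone (both carbinol epimers), via methylcarvone lithium enolate 6 (not isolated)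
Conditions: LiN(iPr)2, THF, −78 °C; acrolein, −78 °C; AcOH, −78 °C
Reagents that add atoms: acrolein, C=CC=O
Why: A lithium enolate aldol addition at −78 °C should attack acrolein at its carbonyl carbon (1,2-addition), and the aldehyde should approach the tetrasubstituted enolate carbon anti to the neighbouring isopropenyl group, as alkyl halides do with this enolate, so that the new quaternary centre (labdane C10) carries its methyl cis and its three-carbon arm trans to isopropenyl, while the carbinol centre is a mixture that step 3 removes.

Step 3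
Reactants: 7 aldol adduct
Product: 8 (5R,6S)-6-acryloyl-6-methylcarvone
Conditions: Dess–Martin periodinane, CH2Cl2, 0 °C → rt
Reagents that add atoms: none
Why: Dess–Martin oxidation of the secondary allylic alcohol under non-aqueous, nearly neutral conditions should give the vinyl ketone without retro-aldol cleavage or conjugate addition to the new enone, and no stereocentre is touched.

Step 4
Reactants: 8 (5R,6S)-6-acryloyl-6-methylcarvone
Product: 9 11-nor-ent-drim-7-ene-1,9-dione
Conditions: Fe(acac)3 (30 mol %), PhSiH3, EtOH/ethylene glycol (5:1), 60 °C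
Reagents that add atoms: none
Why: An iron hydride formed from Fe(acac)3 and PhSiH3 transfers a hydrogen atom to the terminal CH2 of the isopropenyl group, the tertiary C4 radical adds to the unsubstituted terminus (C3) of the vinyl ketone, and the α-keto radical at C2 is reduced by divalent iron to the enolate and protonated by ethanol. The closest known reaction type is the iron-mediated reductive olefin–enone coupling (a Giese-type radical conjugate addition) run intramolecularly. Ring A closes in the 6-endo-trig mode, forming the hindered C3–C4 bond next to the ring fusion under neutral conditions. No new stereocentre arises, since C4 becomes a gem-dimethyl carbon and C2 a methylene; the trans ring fusion is already fixed because the acryloyl group on C10 and the radical-bearing group on C5 are trans on ring B and can only meet diequatorially. The step needs hydrogen-atom transfer to the electron-rich 1,1-disubstituted alkene in the presence of two electron-poor enone alkenes, and attack at the enone terminus; both follow from alkene electronics and from the nucleophilic character of the tertiary radical.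

Step 5
Reactants: 9 11-nor-ent-drim-7-ene-1,9-dione
Product: 10 1-hydroxy-11-nor-ent-drim-7-en-9-one (C1 epimers)
Conditions: NaBH4, MeOH/CH2Cl2, −78 → −40 °C
Reagents that add atoms: none
Why: Borohydride reduction should take the saturated C1 ketone and leave the C9 ketone, which is deactivated by conjugation and shielded by the quaternary C10 and the C8 methyl (the chemoselectivity known from Wieland–Miescher-type enediones), and the C1 carbinol configuration is irrelevant because this oxygen is removed in step 7.

Step 6
Reactants: 10 1-hydroxy-11-nor-ent-drim-7-en-9-one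
Product: 11 C1 O-phenyl thionocarbonate of 10
Conditions: PhOC(S)Cl, pyridine, DMAP (cat.), CH2Cl2, 0 °C → rt
Reagents that add atoms: O-phenyl chlorothionoformate, S=C(Cl)Oc1ccccc1
Why: DMAP-catalysed acylation of the secondary alcohol with phenyl chlorothionoformate (the first half of a Barton–McCombie deoxygenation) uses only amine bases, so the β-hydroxy ketone should not undergo retro-aldol cleavage.

Step 7
Reactants: 11 C1 O-phenyl thionocarbonate
Product: 12 11-nor-ent-drim-7-en-9-one
Conditions: Bu3SnH (3 equiv, 0.3 M), AIBN (cat.), toluene, 100 °C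
Reagents that add atoms: none
Why: In this Barton–McCombie radical deoxygenation the stannyl radical adds to the thiocarbonyl sulfur, the C1–O bond fragments, and the secondary C1 radical is reduced by Bu3SnH, which is kept concentrated so that hydrogen transfer outruns a 1,2-acyl shift of the β-keto radical.

Step 8
Reactants: 12 11-nor-ent-drim-7-en-9-one; 13 2-(2-bromoethyl)-2-methyl-1,3-dioxolane
Product: 15 9-hydroxy-13,13-ethylenedioxy-14,15-dinor-ent-labd-7-ene (C9 configuration left open), via Grignard reagent 14 (not isolated)
Conditions: 13, Mg, THF, 25 °C; then 12, LaCl3·2LiCl (30 mol %), THF, 0 °C; H2O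
Reagents that add atoms: 2-(2-bromoethyl)-2-methyl-1,3-dioxolane, CC1(CCBr)OCCO1
Why: Lanthanum-promoted Grignard 1,2-addition to the hindered enone carbonyl (the lanthanum salt suppressing γ-deprotonation and β-hydride reduction) should give the tertiary allylic alcohol, attack being expected anti to the C10 methyl although the C9 configuration is erased in step 9.

Step 9
Reactants: 15 tertiary allylic alcohol
Product: 16 13,13-ethylenedioxy-14,15-dinor-ent-labd-8-en-7-one
Conditions: pyridinium chlorochromate [C5H5NH][CrO3Cl], 4 Å molecular sieves, CH2Cl2, rt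
Reagents that add atoms: pyridinium chlorochromate, [O-][Cr](=O)(=O)Cl.c1cc[nH+]cc1
Why: In this Dauben–Babler oxidative 1,3-transposition the chromate ester of the tertiary allylic alcohol undergoes [3,3]-sigmatropic shift to C7 and is oxidised there, which moves the carbonyl from C9 to C7 and the alkene to C8=C9 without creating a stereocentre.

Step 10
Reactants: 16 13,13-ethylenedioxy-14,15-dinor-ent-labd-8-en-7-one
Product: 18 13,13-ethylenedioxy-14,15-dinor-ent-labd-7-en-7-yl triflate, via lithium enolate 17 (not isolated)
Conditions: Li (2.2 equiv), t-BuOH (1 equiv), NH3(l)/THF, −78 °C; NH3 evaporated; PhNTf2, THF, 0 °C → rt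
Reagents that add atoms: N-phenylbis(trifluoromethanesulfonimide), O=S(=O)(N(c1ccccc1)S(=O)(=O)C(F)(F)F)C(F)(F)F
Why: Dissolving-metal conjugate reduction of the enone (Birch-type) delivers the β-proton to C9 axially on the face anti to the C10 methyl, which sets H9 trans to C20 with the chain equatorial, and leaves the C7–C8 lithium enolate regiospecifically, which N-phenyltriflimide traps on oxygen as the enol triflate.

Step 11
Reactants: 18 enol triflate
Product: 19 13,13-ethylenedioxy-14,15-dinor-ent-labd-7-ene
Conditions: Pd(OAc)2 (cat.), PPh3, HCO2H, Bu3N, DMF, 60 °C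
Reagents that add atoms: none
Why: Palladium-catalysed formate reduction of an enol triflate (oxidative addition to zerovalent palladium, formate exchange, decarboxylation and C–H reductive elimination) should replace the triflate by hydrogen with the C7=C8 position and the C9 stereocentre unchanged.

Step 12
Reactants: 19 13,13-ethylenedioxy-14,15-dinor-ent-labd-7-ene
Product: 20 13,13-ethylenedioxy-14,15-dinor-ent-labd-7-en-6-one
Conditions: CrO3, 3,5-dimethylpyrazole, CH2Cl2, −20 °C
Reagents that add atoms: chromium trioxide, O=[Cr](=O)=O
Why: Allylic C–H oxidation with the CrO3–3,5-dimethylpyrazole complex should convert the ring methylene C6 into the ketone, as it does with Δ7-sterols that also carry a tertiary allylic C9–H, giving the 7-en-6-one without change at C5 or C9.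

Step 13
Reactants: 20 13,13-ethylenedioxy-14,15-dinor-ent-labd-7-en-6-one
Product: 21 ent-7α,8α-epoxy-13,13-ethylenedioxy-14,15-dinor-labdan-6-one (epoxide oxygen trans to C20)
Conditions: 30% H2O2, NaOH (cat.), MeOH, 0 °C → rt
Reagents that add atoms: hydrogen peroxide, OO
Why: In this Weitz–Scheffer nucleophilic epoxidation hydroperoxide adds to the β-carbon C8 on the face anti to the axial C10 methyl and the enolate closes onto oxygen, so the C8–O bond ends up trans to C20 and C17 cis to it.

Step 14
Reactants: 21 epoxy ketone
Product: 22 ent-8α-hydroxy-13,13-ethylenedioxy-14,15-dinor-labdan-6-one (8-OH equatorial, trans to C20)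
Conditions: SmI2 (2.2 equiv), THF/MeOH, −78 °C
Reagents that add atoms: none
Why: SmI2 reductive opening of an α,β-epoxy ketone cleaves the Cα–O bond at C7 by two single-electron transfers and leaves the β-hydroxy ketone with the C8 carbinol configuration retained, at −78 °C with methanol present so that the ketone is not reduced further and water is not eliminated.

Step 15
Reactants: 22 β-hydroxy ketone
Product: 23 ent-6α,8α-dihydroxy-13,13-ethylenedioxy-14,15-dinor-labdane (both OH equatorial, trans to C20)
Conditions: Li, EtOH, NH3(l)/THF, −78 °C; solid NH4Cl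
Reagents that add atoms: none
Why: Dissolving-metal reduction of the hindered ketone proceeds through a ketyl that is protonated to the thermodynamically preferred equatorial alcohol, placing the C6 hydroxyl trans to the C10 methyl and away from the syn-axial C20 and C4 methyls that the alcohol from hydride attack on the open face would have to face.

Step 16
Reactants: 23 diol ketal
Product: 24 ent-6α,8α-dihydroxy-14,15-dinorlabdan-13-one
Conditions: 1 M HCl, THF, rt
Reagents that add atoms: water, O
Why: Acid-catalysed acetal hydrolysis under mild aqueous conditions should free the methyl ketone without dehydrating the tertiary C8 alcohol, and no stereocentre is involved.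

Step 17
Reactants: 24 dihydroxy methyl ketone; 25 trimethyl phosphonoacetate
Product: 27 methyl (13E)-ent-6α,8α-dihydroxylabd-13-en-15-oate (target), via sodium phosphonate 26 (not isolated)
Conditions: (MeO)2P(O)CH2CO2Me, NaH, THF, 0 °C; then 24, reflux
Reagents that add atoms: trimethyl phosphonoacetate, COC(=O)CP(=O)(OC)OC
Why: Horner–Wadsworth–Emmons olefination of the methyl ketone with the preformed sodium phosphonate should give the trisubstituted enoate mainly as the E isomer (ester trans to the larger C12 chain) under reversible addition, the weakly basic phosphonate anion leaving the two hydroxyls untouched and any Z isomer being removed by chromatography.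

**Compound list**

1 | (S)-carvone, (5S)-2-methyl-5-(prop-1-en-2-yl)cyclohex-2-en-1-one | CC1=CC[C@@H](CC1=O)C(C)=C | starting material
2 | iodomethane | CI | starting material
3 | kinetic lithium dienolate of carvone (O–Li on C1, C1=C6 and C2=C3), formed in situ | CC1=CC[C@@H](C=C1O[Li])C(C)=C | intermediate
4 | (5S,6RS)-2,6-dimethyl-5-(prop-1-en-2-yl)cyclohex-2-en-1-one (6-methylcarvone, C6 epimers) | CC1=CC[C@@H](C(C)C1=O)C(C)=C | intermediate
5 | acrolein (prop-2-enal) | C=CC=O | starting material
6 | lithium enolate of 4 (O–Li on C1, C1=C6), formed in situ | CC1=CC[C@@H](C(C)=C1O[Li])C(C)=C | intermediate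
7 | (5R,6S)-6-(1-hydroxyprop-2-en-1-yl)-2,6-dimethyl-5-(prop-1-en-2-yl)cyclohex-2-en-1-one (hydroxyallyl arm trans to isopropenyl, carbinol epimers) | O=C1[C@](C)(C(O)C=C)[C@@H](C(C)=C)CC=C1C | intermediate
8 | (5R,6S)-6-acryloyl-2,6-dimethyl-5-(prop-1-en-2-yl)cyclohex-2-en-1-one (acryloyl trans to isopropenyl) | O=C1[C@](C)(C(=O)C=C)[C@@H](C(C)=C)CC=C1C | intermediate
9 | 11-nor-ent-drim-7-ene-1,9-dione, (4aR,8aS)-2,5,5,8a-tetramethyl-4a,5,6,7-tetrahydronaphthalene-1,8(4H,8aH)-dione (trans-fused) | O=C1[C@]2(C)C(=O)CCC(C)(C)[C@H]2CC=C1C | intermediate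
10 | 1-hydroxy-11-nor-ent-drim-7-en-9-one (C1 epimers) | O=C1[C@]2(C)C(O)CCC(C)(C)[C@H]2CC=C1C | intermediate
11 | O-phenyl thionocarbonate of 10 at the C1 oxygen | O=C1[C@]2(C)C(OC(=S)Oc3ccccc3)CCC(C)(C)[C@H]2CC=C1C | intermediate
12 | 11-nor-ent-drim-7-en-9-one, (4aR,8aR)-2,5,5,8a-tetramethyl-4a,5,6,7,8,8a-hexahydronaphthalen-1(4H)-one | O=C1[C@]2(C)CCCC(C)(C)[C@H]2CC=C1C | intermediate
13 | 2-(2-bromoethyl)-2-methyl-1,3-dioxolane | CC1(CCBr)OCCO1 | starting material
14 | [2-(2-methyl-1,3-dioxolan-2-yl)ethyl]magnesium bromide, formed in situ | CC1(CC[Mg]Br)OCCO1 | intermediate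
15 | 9-hydroxy-13,13-ethylenedioxy-14,15-dinor-ent-labd-7-ene (tertiary allylic alcohol, C9 configuration left open) | OC1(CCC3(C)OCCO3)[C@]2(C)CCCC(C)(C)[C@H]2CC=C1C | intermediate
16 | 13,13-ethylenedioxy-14,15-dinor-ent-labd-8-en-7-one | CC1=C(CCC3(C)OCCO3)[C@]2(C)CCCC(C)(C)[C@H]2CC1=O | intermediate
17 | lithium C7–C8 enolate of the 7-ketone (H9 trans to C20), formed in situ | CC1(CC[C@H]2[C@]3(C)CCCC(C)(C)[C@H]3CC(O[Li])=C2C)OCCO1 | intermediate
18 | 13,13-ethylenedioxy-14,15-dinor-ent-labd-7-en-7-yl trifluoromethanesulfonate (H9 trans to C20, chain equatorial) | CC1(CC[C@H]2[C@]3(C)CCCC(C)(C)[C@H]3CC(OS(=O)(=O)C(F)(F)F)=C2C)OCCO1 | intermediate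
19 | 13,13-ethylenedioxy-14,15-dinor-ent-labd-7-ene | CC1(CC[C@H]2[C@]3(C)CCCC(C)(C)[C@H]3CC=C2C)OCCO1 | intermediate
20 | 13,13-ethylenedioxy-14,15-dinor-ent-labd-7-en-6-one | CC1(CC[C@H]2[C@]3(C)CCCC(C)(C)[C@H]3C(=O)C=C2C)OCCO1 | intermediate
21 | ent-7α,8α-epoxy-13,13-ethylenedioxy-14,15-dinor-labdan-6-one (epoxide oxygen trans to C20) | CC1(CC[C@H]2[C@]3(C)CCCC(C)(C)[C@H]3C(=O)[C@@H]4O[C@@]42C)OCCO1 | intermediate
22 | ent-8α-hydroxy-13,13-ethylenedioxy-14,15-dinor-labdan-6-one (8-OH trans to C20, C17 cis to C20) | CC1(CC[C@H]2[C@]3(C)CCCC(C)(C)[C@H]3C(=O)C[C@]2(C)O)OCCO1 | intermediate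
23 | ent-6α,8α-dihydroxy-13,13-ethylenedioxy-14,15-dinor-labdane (both OH equatorial, trans to C20) | CC1(CC[C@H]2[C@]3(C)CCCC(C)(C)[C@H]3[C@H](O)C[C@]2(C)O)OCCO1 | intermediate
24 | ent-6α,8α-dihydroxy-14,15-dinorlabdan-13-one | CC(=O)CC[C@H]1[C@]2(C)CCCC(C)(C)[C@H]2[C@H](O)C[C@]1(C)O | intermediate
25 | trimethyl phosphonoacetate | COC(=O)CP(=O)(OC)OC | starting material
26 | sodium salt of trimethyl phosphonoacetate, formed in situ | [Na+].COC(=O)[CH-]P(=O)(OC)OC | intermediate
27 | methyl (13E)-ent-6α,8α-dihydroxylabd-13-en-15-oate, (5R,6R,8S,9S,10R) | COC(=O)/C=C(\C)CC[C@H]1[C@]2(C)CCCC(C)(C)[C@H]2[C@H](O)C[C@]1(C)O | target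

**Count**

Total step count: 17. Longest linear sequence: 17 steps, from (S)-carvone 1 to 27; compounds 2, 5, 13 and 25 are bought.

**Steps most likely to fail**

Step 12. The oxidant may abstract the tertiary allylic C9–H or a C17 hydrogen instead of a C6 hydrogen, or oxidise further, so that conversion to the 7-en-6-one stays low. Fallback, setting out from alkene 19: epoxidation with mCPBA (NaHCO3, CH2Cl2, 0 °C) on the face anti to the C10 methyl should give the 7,8-epoxide F3. Opening with PhSeNa (from (PhSe)2 and NaBH4, EtOH, reflux) at the secondary C7 should give the hydroxy selenide F4, whose selenoxide (H2O2, THF, 0 °C → rt) eliminates syn towards C6 to the tertiary allylic alcohol F5. Oxidative 1,3-transposition with pyridinium chlorochromate, as in step 9, then carries oxygen to C6 and returns to enone 20.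

Step 15. In the basic medium the β-hydroxy ketone may fragment by retro-aldol reaction through the C8 alkoxide before the ketone is reduced. Fallback, setting out from hydroxy ketone 22: silylation of the tertiary hydroxyl with N-(trimethylsilyl)imidazole (CH2Cl2, rt) should give the silyl ether F6, which cannot form the alkoxide. Reduction with Li/EtOH in NH3 as above should then give the equatorial C6 alcohol F7. The aqueous HCl of step 16 removes the silyl group together with the dioxolane, so the sequence rejoins the route at 24.

Step 7. The C1 radical may attack the neighbouring C9 carbonyl and undergo 1,2-acyl migration (the ring-expansion pathway of β-keto radicals) in competition with hydrogen transfer from the stannane. Fallback, setting out from dione 9 (steps 5 and 6 are then not needed): KN(SiMe3)2 and PhNTf2 (THF, −78 °C) should convert the more readily enolised C1 ketone into the enol triflate F1. Formate reduction with Pd(OAc)2/PPh3/HCO2H/Bu3N, as in step 11, gives the 1,7-dien-9-one F2. Diimide (from KO2CN=NCO2K and AcOH, MeOH, rt) then saturates only the cis-disubstituted C1=C2 alkene and returns to enone 12.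

**Further compounds**

F1 | step 7 | 9-oxo-11-nor-ent-drima-1,7-dien-1-yl trifluoromethanesulfonate | O=C1[C@]2(C)C(OS(=O)(=O)C(F)(F)F)=CCC(C)(C)[C@H]2CC=C1C
F2 | step 7 | 11-nor-ent-drima-1,7-dien-9-one | O=C1[C@]2(C)C=CCC(C)(C)[C@H]2CC=C1C
F3 | step 12 | ent-7α,8α-epoxy-13,13-ethylenedioxy-14,15-dinor-labdane (epoxide oxygen trans to C20) | CC1(CC[C@H]2[C@]3(C)CCCC(C)(C)[C@H]3C[C@@H]4O[C@@]42C)OCCO1
F4 | step 12 | 7-(phenylselanyl)-13,13-ethylenedioxy-14,15-dinor-ent-labdan-8-ol (SePh cis to C20, OH trans to C20) | CC1(CC[C@H]2[C@]3(C)CCCC(C)(C)[C@H]3C[C@@H]([Se]c4ccccc4)[C@]2(C)O)OCCO1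
F5 | step 12 | 13,13-ethylenedioxy-14,15-dinor-ent-labd-6-en-8-ol (OH trans to C20) | CC1(CC[C@H]2[C@]3(C)CCCC(C)(C)[C@H]3C=C[C@]2(C)O)OCCO1
F6 | step 15 | 8-O-trimethylsilyl ether of 22 | CC1(CC[C@H]2[C@]3(C)CCCC(C)(C)[C@H]3C(=O)C[C@]2(C)O[Si](C)(C)C)OCCO1
F7 | step 15 | 8-O-trimethylsilyl ether of 23 | CC1(CC[C@H]2[C@]3(C)CCCC(C)(C)[C@H]3[C@H](O)C[C@]2(C)O[Si](C)(C)C)OCCO1
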